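**Retrosynthetic overview**
- Target ⇐ double acylation of the C1/C12 diol ⇐ desilylation ⇐ Ni/Cr addition of a bought β‑bromobutenolide to a C12 aldehyde ⇐ Wacker oxidation of a C9 vinyl group ⇐ acetylation and ester reduction of the decalin core.
- Decalin core ⇐ one operation on an acyclic precursor: HAT‑initiated 6‑endo Giese closure C9–C10 (ring B), then aldol closure C5–C4 (ring A) of the enolate so formed onto a chloromethyl ketone; this sets C9, C10, C5 and C4 and delivers the chlorohydrin directly.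
- Acyclic precursor ⇐ gold oxidation of a terminal alkyne to the chloromethyl ketone ⇐ Ni/Cr coupling (C5–C6) of a (E)-α‑iodo enoate (C1–C5, C10, C18, C19) with a dienal (C6–C9, C11, C12, C17, C20).
- Iodo enoate ⇐ pent‑4‑ynal + methyl propiolate (C1 stereocentre); dienal ⇐ crotonaldehyde + silylacetylene (C8 stereocentre) + ethylene.
- Ring order: rings A and B together in the key step; the butenolide ring is bought and attached afterwards.

Assumption: pent‑4‑ynal is bought (otherwise one oxidation from pent‑4‑yn‑1‑ol); positions are given in clerodane numbering; each named ligand enantiomer is the one expected to give the stated configuration and is swapped if the sense proves opposite.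

**Route**

Step 1
Reactants: 1 pent-4-ynal; 2 methyl prop-2-ynoate
Product: 3 methyl (4R)-4-hydroxyocta-2,7-diynoate
Conditions: Me2Zn (3 equiv), (S,S)-ProPhenol (20 mol%), Ph3P=O (40 mol%), toluene, 0 °C; aq NH4Cl
Reagents that add atoms: none
Why: Trost zinc–ProPhenol asymmetric alkynylation, in which only the acidic propiolate C–H is zincated (the unactivated alkyne of 1 is not) and the dinuclear zinc catalyst delivers the acetylide to one aldehyde face, setting C1 (4R here).

Step 2
Reactants: 3 methyl (4R)-4-hydroxyocta-2,7-diynoate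
Product: 4 methyl (4R)-4-[(tert-butyldimethylsilyl)oxy]octa-2,7-diynoate
Conditions: TBSCl, imidazole, DMF, 0 °C to rt
Reagents that add atoms: tert-butyldimethylsilyl chloride, CC(C)(C)[Si](C)(C)Cl
Why: Imidazole-promoted silyl ether formation, which blocks butenolide formation from the later (Z)-γ-hydroxy enoate and protects C1–OH until step 14.

Step 3
Reactants: 4 methyl (4R)-4-[(tert-butyldimethylsilyl)oxy]octa-2,7-diynoate
Product: 6 methyl (2E,4R)-4-[(tert-butyldimethylsilyl)oxy]-2-iodooct-2-en-7-ynoate, via vinylalane 5 (not isolated)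
Conditions: i-Bu2AlH (1.2 equiv), HMPA, THF, 0 °C; then I2, −78 to 0 °C
Reagents that add atoms: iodine, [I][I]
Why: Conjugate hydroalumination of the ynoate (hydride to C10, aluminium on C5) followed by iodinolysis with retention leaves the C1 chain cis to the ester, and the isolated terminal alkyne is not hydroaluminated at 0 °C.

Step 4
Reactants: 7 (E)-but-2-enal; 8 ethynyltri(propan-2-yl)silane
Product: 9 (3R)-3-methyl-5-[tri(propan-2-yl)silyl]pent-4-ynal
Conditions: [Rh(OAc)(C2H4)2]2 (2.5 mol%), (S)-DTBM-SEGPHOS (6 mol%), MeOH, 40 °C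
Reagents that add atoms: none
Why: Hayashi–Nishimura rhodium-catalysed asymmetric conjugate alkynylation of an enal, where the bulky silyl group suppresses alkyne dimerisation and the chiral bisphosphine sets C8 (3R here).

Step 5
Reactants: 9 (3R)-3-methyl-5-[tri(propan-2-yl)silyl]pent-4-ynal
Product: 10 (3R)-3-methylpent-4-ynal
Conditions: n-Bu4NF, AcOH, THF, 0 °C; used as a solution
Reagents that add atoms: none
Why: Fluoride protodesilylation of the alkynylsilane, buffered with AcOH so that the aldehyde does not self-condense; the β-stereocentre cannot epimerise.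

Step 6
Reactants: 10 (3R)-3-methylpent-4-ynal
Product: 11 (3R)-3-methyl-4-methylidenehex-5-enal
Conditions: second-generation Grubbs catalyst (5 mol%), ethylene (1 atm), CH2Cl2, rt
Reagents that add atoms: ethylene, C=C
Why: Ene–yne cross-metathesis with ethylene converts the terminal alkyne into the 2-substituted buta-1,3-diene (C20 and C12 come from ethylene) without touching the aldehyde or C8.

Step 7
Reactants: 6 methyl (2E,4R)-4-[(tert-butyldimethylsilyl)oxy]-2-iodooct-2-en-7-ynoate; 11 (3R)-3-methyl-4-methylidenehex-5-enal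
Product: 12 methyl (2Z,4R)-4-[(tert-butyldimethylsilyl)oxy]-2-[(1S,3R)-1-hydroxy-3-methyl-4-methylidenehex-5-en-1-yl]oct-2-en-7-ynoate
Conditions: CrCl2 (4 equiv), (R)-N-[2-(4-isopropyl-4,5-dihydrooxazol-2-yl)-6-methylphenyl]methanesulfonamide (4.4 equiv), Et3N, THF; then NiCl2 (10 mol%), 6, 11, rt
Reagents that add atoms: none
Why: Asymmetric Nozaki–Hiyama–Kishi coupling, in which zerovalent nickel inserts into the C–I bond with retention of alkene geometry and the chiral sulfonamide–chromium alkenyl adds to one aldehyde face to set C6 (S) under reagent control.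

Step 8
Reactants: 12 methyl (2Z,4R)-4-[(tert-butyldimethylsilyl)oxy]-2-[(1S,3R)-1-hydroxy-3-methyl-4-methylidenehex-5-en-1-yl]oct-2-en-7-ynoate
Product: 13 methyl (2Z,4R)-4-[(tert-butyldimethylsilyl)oxy]-8-chloro-2-[(1S,3R)-1-hydroxy-3-methyl-4-methylidenehex-5-en-1-yl]-7-oxooct-2-enoate
Conditions: IPrAuNTf2 (5 mol%), 8-methylquinoline N-oxide (1.5 equiv), MsOH (1.2 equiv, slow addition), ClCH2CH2Cl, rt
Reagents that add atoms: 8-methylquinoline N-oxide, Cc1cccc2ccc[n+]([O-])c12; 1,2-dichloroethane, ClCCCl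
Why: Gold-catalysed alkyne oxidation, where the N-oxide attacks the internal carbon of the gold-bound terminal alkyne and the α-oxo gold carbene abstracts chloride from the solvent and is protonated, giving the chloromethyl ketone while the enoate and diene stay unactivated.

Step 9
Reactants: 13 methyl (2Z,4R)-4-[(tert-butyldimethylsilyl)oxy]-8-chloro-2-[(1S,3R)-1-hydroxy-3-methyl-4-methylidenehex-5-en-1-yl]-7-oxooct-2-enoate
Product: 15 methyl 1β-[(tert-butyldimethylsilyl)oxy]-18-chloro-4α,6α-dihydroxy-13,14,15,16-tetranor-neo-clerod-11-en-19-oate, via ester enolate 14 (not isolated)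
Conditions: Fe(acac)3 (30 mol%), PhSiH2(Oi-Pr) (2.5 equiv), THF (0.005 M), 0 °C to rt
Reagents that add atoms: none
Why: Proposed new method: hydrogen-atom transfer from the iron hydride to C20 of the diene gives a tertiary allyl radical that adds 6-endo to C10 of the (Z)-enoate through a chair with C6–OH and C8–Me equatorial (ring B; 1,3-allylic strain in the planar allyl radical puts vinyl equatorial and the new methyl axial at C9), and the α-ester radical is reduced to an iron enolate that closes ring A by a chelated aldol onto the chloromethyl ketone from the face away from the axial C9 methyl (trans-decalin, axial CO2Me, equatorial 4-OH); the closest known reaction type is the iron-catalysed MHAT radical–polar crossover (Giese/aldol) polycyclisation of alkenes bearing enal or enone acceptors and carbonyl traps.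

Step 10
Reactants: 15 methyl 1β-[(tert-butyldimethylsilyl)oxy]-18-chloro-4α,6α-dihydroxy-13,14,15,16-tetranor-neo-clerod-11-en-19-oate
Product: 16 1β-[(tert-butyldimethylsilyl)oxy]-18-chloro-13,14,15,16-tetranor-neo-clerod-11-ene-4α,6α,19-triol
Conditions: i-Bu2AlH (6 equiv), CH2Cl2, −78 to 0 °C; Rochelle salt
Reagents that add atoms: none
Why: Ester reduction with i-Bu2AlH, chosen because the aluminium alkoxide of the C4 hydroxyl is too weakly nucleophilic at low temperature to close onto CH2Cl (LiAlH4 is avoided for that reason).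

Step 11
Reactants: 16 1β-[(tert-butyldimethylsilyl)oxy]-18-chloro-13,14,15,16-tetranor-neo-clerod-11-ene-4α,6α,19-triol
Product: 17 6α,19-diacetoxy-1β-[(tert-butyldimethylsilyl)oxy]-18-chloro-13,14,15,16-tetranor-neo-clerod-11-en-4α-ol
Conditions: Ac2O, pyridine, DMAP (10 mol%), CH2Cl2, rt
Reagents that add atoms: acetic anhydride, CC(=O)OC(C)=O
Why: DMAP-catalysed acetylation of the primary and the secondary hydroxyl, while the tertiary C4–OH next to the quaternary centre does not react.

Step 12
Reactants: 17 6α,19-diacetoxy-1β-[(tert-butyldimethylsilyl)oxy]-18-chloro-13,14,15,16-tetranor-neo-clerod-11-en-4α-ol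
Product: 18 6α,19-diacetoxy-1β-[(tert-butyldimethylsilyl)oxy]-18-chloro-4α-hydroxy-13,14,15,16-tetranor-neo-clerodan-12-al
Conditions: PdCl2(PhCN)2 (12 mol%), CuCl2·2H2O (12 mol%), AgNO2 (6 mol%), t-BuOH/MeNO2 15:1, O2 (1 atm), rt
Reagents that add atoms: dioxygen, O=O
Why: Aldehyde-selective (anti-Markovnikov) Wacker oxidation under nitrite co-catalysis, with attack at the internal carbon further blocked by the adjacent quaternary C9.

Step 13
Reactants: 18 6α,19-diacetoxy-1β-[(tert-butyldimethylsilyl)oxy]-18-chloro-4α-hydroxy-13,14,15,16-tetranor-neo-clerodan-12-al; 19 4-bromofuran-2(5H)-one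
Product: 20 (12S)-6α,19-diacetoxy-1β-[(tert-butyldimethylsilyl)oxy]-18-chloro-4α,12-dihydroxy-neo-clerod-13-en-15,16-olide
Conditions: CrCl2 (4 equiv), (R)-N-[2-(4-isopropyl-4,5-dihydrooxazol-2-yl)-6-methylphenyl]methanesulfonamide (4.4 equiv), Et3N, THF; then NiCl2 (10 mol%), 19 (2 equiv), rt
Reagents that add atoms: none
Why: Asymmetric Nozaki–Hiyama–Kishi coupling of the β-bromobutenolide, chemoselective for the aldehyde over acetates, lactone and alkyl chloride, with C12 (S) set by the chiral chromium ligand because the quaternary C9 transmits no useful substrate bias.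

Step 14
Reactants: 20 (12S)-6α,19-diacetoxy-1β-[(tert-butyldimethylsilyl)oxy]-18-chloro-4α,12-dihydroxy-neo-clerod-13-en-15,16-olide
Product: 21 (12S)-6α,19-diacetoxy-18-chloro-1β,4α,12-trihydroxy-neo-clerod-13-en-15,16-olide
Conditions: HF·pyridine, pyridine, THF, 0 °C to rt
Reagents that add atoms: none
Why: Buffered fluoride desilylation, mild enough for the acetates, the butenolide and the chlorohydrin.

Step 15
Reactants: 21 (12S)-6α,19-diacetoxy-18-chloro-1β,4α,12-trihydroxy-neo-clerod-13-en-15,16-olide; 22 (2S)-2-methylbutanoic anhydride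
Product: 23 ajugaciliatin A
Conditions: 22 (4 equiv), DMAP (1 equiv), Et3N, CH2Cl2, rt to 35 °C
Reagents that add atoms: none
Why: DMAP-catalysed acylation of both secondary hydroxyls (C1 and C12) with the enantiopure anhydride, which leaves the tertiary C4–OH free and does not epimerise the acyl α-stereocentre.

**Compound list**

1 | pent-4-ynal | C#CCCC=O | starting material
2 | methyl prop-2-ynoate | C#CC(=O)OC | starting material
3 | methyl (4R)-4-hydroxyocta-2,7-diynoate | COC(=O)C#C[C@H](O)CCC#C | intermediate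
4 | methyl (4R)-4-[(tert-butyldimethylsilyl)oxy]octa-2,7-diynoate | COC(=O)C#C[C@H](O[Si](C)(C)C(C)(C)C)CCC#C | intermediate
5 | methyl (2E,4R)-4-[(tert-butyldimethylsilyl)oxy]-2-(diisobutylalumanyl)oct-2-en-7-ynoate (vinylalane, C1 chain cis to the ester) | COC(=O)/C([Al](CC(C)C)CC(C)C)=C\[C@H](O[Si](C)(C)C(C)(C)C)CCC#C | intermediate
6 | methyl (2E,4R)-4-[(tert-butyldimethylsilyl)oxy]-2-iodooct-2-en-7-ynoate | COC(=O)/C(I)=C\[C@H](O[Si](C)(C)C(C)(C)C)CCC#C | intermediate
7 | (E)-but-2-enal | C/C=C/C=O | starting material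
8 | ethynyltri(propan-2-yl)silane | C#C[Si](C(C)C)(C(C)C)C(C)C | starting material
9 | (3R)-3-methyl-5-[tri(propan-2-yl)silyl]pent-4-ynal | CC(C)[Si](C(C)C)(C(C)C)C#C[C@H](C)CC=O | intermediate
10 | (3R)-3-methylpent-4-ynal | C#C[C@H](C)CC=O | intermediate
11 | (3R)-3-methyl-4-methylidenehex-5-enal | C=CC(=C)[C@H](C)CC=O | intermediate
12 | methyl (2Z,4R)-4-[(tert-butyldimethylsilyl)oxy]-2-[(1S,3R)-1-hydroxy-3-methyl-4-methylidenehex-5-en-1-yl]oct-2-en-7-ynoate | C=CC(=C)[C@H](C)C[C@H](O)/C(C(=O)OC)=C/[C@H](O[Si](C)(C)C(C)(C)C)CCC#C | intermediate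
13 | methyl (2Z,4R)-4-[(tert-butyldimethylsilyl)oxy]-8-chloro-2-[(1S,3R)-1-hydroxy-3-methyl-4-methylidenehex-5-en-1-yl]-7-oxooct-2-enoate | C=CC(=C)[C@H](C)C[C@H](O)/C(C(=O)OC)=C/[C@H](O[Si](C)(C)C(C)(C)C)CCC(=O)CCl | intermediate
14 | iron-bound ester enolate of the ring-B Giese adduct, drawn as the free enolate (C9 α-Me/β-vinyl, C8 α-Me, C6 α-OH, C10 β-H, chloromethyl ketone side chain still open) | C=C[C@@]1(C)[C@H](C)C[C@H](O)C(=C([O-])OC)[C@@H]1[C@H](O[Si](C)(C)C(C)(C)C)CCC(=O)CCl | intermediate
15 | methyl 1β-[(tert-butyldimethylsilyl)oxy]-18-chloro-4α,6α-dihydroxy-13,14,15,16-tetranor-neo-clerod-11-en-19-oate (trans-decalin, 10β-H, 5α-CO2Me, 8α-Me, 9α-Me, 9β-vinyl, 4β-CH2Cl) | C=C[C@@]1(C)[C@H](C)C[C@H](O)[C@]2(C(=O)OC)[C@@H]1[C@H](O[Si](C)(C)C(C)(C)C)CC[C@]2(O)CCl | intermediate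
16 | 1β-[(tert-butyldimethylsilyl)oxy]-18-chloro-13,14,15,16-tetranor-neo-clerod-11-ene-4α,6α,19-triol | C=C[C@@]1(C)[C@H](C)C[C@H](O)[C@]2(CO)[C@@H]1[C@H](O[Si](C)(C)C(C)(C)C)CC[C@]2(O)CCl | intermediate
17 | 6α,19-diacetoxy-1β-[(tert-butyldimethylsilyl)oxy]-18-chloro-13,14,15,16-tetranor-neo-clerod-11-en-4α-ol | C=C[C@@]1(C)[C@H](C)C[C@H](OC(C)=O)[C@]2(COC(C)=O)[C@@H]1[C@H](O[Si](C)(C)C(C)(C)C)CC[C@]2(O)CCl | intermediate
18 | 6α,19-diacetoxy-1β-[(tert-butyldimethylsilyl)oxy]-18-chloro-4α-hydroxy-13,14,15,16-tetranor-neo-clerodan-12-al | O=CC[C@@]1(C)[C@H](C)C[C@H](OC(C)=O)[C@]2(COC(C)=O)[C@@H]1[C@H](O[Si](C)(C)C(C)(C)C)CC[C@]2(O)CCl | intermediate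
19 | 4-bromofuran-2(5H)-one | O=C1C=C(Br)CO1 | starting material
20 | (12S)-6α,19-diacetoxy-1β-[(tert-butyldimethylsilyl)oxy]-18-chloro-4α,12-dihydroxy-neo-clerod-13-en-15,16-olide | O[C@@H](C[C@@]1(C)[C@H](C)C[C@H](OC(C)=O)[C@]2(COC(C)=O)[C@@H]1[C@H](O[Si](C)(C)C(C)(C)C)CC[C@]2(O)CCl)C1=CC(=O)OC1 | intermediate
21 | (12S)-6α,19-diacetoxy-18-chloro-1β,4α,12-trihydroxy-neo-clerod-13-en-15,16-olide | O[C@@H](C[C@@]1(C)[C@H](C)C[C@H](OC(C)=O)[C@]2(COC(C)=O)[C@@H]1[C@H](O)CC[C@]2(O)CCl)C1=CC(=O)OC1 | intermediate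
22 | (2S)-2-methylbutanoic anhydride | CC[C@H](C)C(=O)OC(=O)[C@@H](C)CC | starting material
23 | ajugaciliatin A | CC[C@H](C)C(=O)O[C@@H](C[C@@]1(C)[C@H](C)C[C@H](OC(C)=O)[C@]2(COC(C)=O)[C@@H]1[C@H](OC(=O)[C@@H](C)CC)CC[C@]2(O)CCl)C1=CC(=O)OC1 | target

**Totals and risks**

Total step count: 15. Longest linear sequence: 12 steps (steps 4–15 from crotonaldehyde; equally steps 1–3 and 7–15 from pent‑4‑ynal).

Most likely to fail:

1. Step 9 (bicyclisation). The iron enolate may be protonated before the aldol, or the allyl radical may be reduced before it cyclises. The fallback sets out from alkyne 12, skipping step 8, and closes ring A by a radical instead of a polar step. With Fe(acac)3 and PhSiH3 in EtOH at 60 °C the C9 allyl radical closes ring B as before. The α-ester radical at C5 then adds 6-exo-dig to the pendant terminal alkyne, and the vinyl radical takes a hydrogen atom from the silane. This gives methyl 1β-[(tert-butyldimethylsilyl)oxy]-6α-hydroxy-13,14,15,16-tetranor-neo-cleroda-4(18),11-dien-19-oate F1. N‑Chlorosuccinimide in aqueous acetone then adds HOCl across the exocyclic C4=C18 alkene, with the chloronium on the open β face and water attacking the tertiary carbon from the α face. The hindered C9 vinyl group reacts much more slowly. The route is rejoined at 15.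

2. Step 8 (gold oxidation). The acid may attack the diene or the silyl ether, and chloride abstraction may be inefficient on this substrate. The fallback sets out from 12 and puts chlorine on the alkyne first. NCS with AgOAc (10 mol%) in acetone gives methyl (2Z,4R)-4-[(tert-butyldimethylsilyl)oxy]-8-chloro-2-[(1S,3R)-1-hydroxy-3-methyl-4-methylidenehex-5-en-1-yl]oct-2-en-7-ynoate F2. Acid-free hydration of the chloroalkyne with Ph3PAuNTf2 in wet dioxane puts oxygen on the internal carbon and returns the route at 13.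

3. Step 7 (asymmetric coupling of the α‑iodo enoate). Reactivity or diastereoselectivity at C6 may be poor. The fallback sets out from ynoate 4 (iodide 6 is not made) and aldehyde 11. Vinylalumination of 4 with i‑Bu2AlH/HMPA followed by addition of 11 gives the C6‑epimeric alcohols methyl (2Z,4R)-4-[(tert-butyldimethylsilyl)oxy]-2-[(1RS,3R)-1-hydroxy-3-methyl-4-methylidenehex-5-en-1-yl]oct-2-en-7-ynoate F3. Dess–Martin periodinane buffered with NaHCO3 gives methyl (2Z,4R)-4-[(tert-butyldimethylsilyl)oxy]-2-[(3R)-3-methyl-4-methylidenehex-5-enoyl]oct-2-en-7-ynoate F4. This ketone is reduced at once with (R)-Me-CBS and catecholborane at −78 °C, before the alkylidene β‑keto ester can isomerise, which returns the route at 12.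

**Further compounds**

F1 | step 9 | methyl 1β-[(tert-butyldimethylsilyl)oxy]-6α-hydroxy-13,14,15,16-tetranor-neo-cleroda-4(18),11-dien-19-oate | C=C[C@@]1(C)[C@H](C)C[C@H](O)[C@]2(C(=O)OC)[C@@H]1[C@H](O[Si](C)(C)C(C)(C)C)CCC2=C
F2 | step 8 | methyl (2Z,4R)-4-[(tert-butyldimethylsilyl)oxy]-8-chloro-2-[(1S,3R)-1-hydroxy-3-methyl-4-methylidenehex-5-en-1-yl]oct-2-en-7-ynoate | C=CC(=C)[C@H](C)C[C@H](O)/C(C(=O)OC)=C/[C@H](O[Si](C)(C)C(C)(C)C)CCC#CCl
F3 | step 7 | methyl (2Z,4R)-4-[(tert-butyldimethylsilyl)oxy]-2-[(1RS,3R)-1-hydroxy-3-methyl-4-methylidenehex-5-en-1-yl]oct-2-en-7-ynoate (both carbinol epimers) | C=CC(=C)[C@H](C)CC(O)/C(C(=O)OC)=C/[C@H](O[Si](C)(C)C(C)(C)C)CCC#C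
F4 | step 7 | methyl (2Z,4R)-4-[(tert-butyldimethylsilyl)oxy]-2-[(3R)-3-methyl-4-methylidenehex-5-enoyl]oct-2-en-7-ynoate | C=CC(=C)[C@H](C)CC(=O)/C(C(=O)OC)=C/[C@H](O[Si](C)(C)C(C)(C)C)CCC#C
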